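Numbering: the core is counted as tricyclo[4.2.1.1(2,5)]deca-3,7-diene, so C2 is the methylated quaternary bridgehead, C3 and C7 carry the cyclopropyl groups, C8 carries the second methyl, and C9 and C10 are the CH2 bridges.
Retrosynthesis: both ring alkenes C3=C4 and C7=C8 are cut first (back to four carbonyl carbons on a cyclohexane), then the C8–CH3 and C2–CH3 bonds, then the two bonds from C3 and C7 to the cyclopropanes, and last the bond between each cyclopropane and its oxobutyl chain.
Enabling feature: on the six-membered ring C1–C2–C10–C5–C6–C9 the four exocyclic carbons C8, C3, C4 and C7 are all cis, and the two identical cyclopropyl groups sit on C3 and C7, which the twofold axis of the unsubstituted core maps onto each other; a meso all-cis cyclohexane bis-anhydride has the same symmetry.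
Forward order: cyclopropane (from a cyclopropene, chain joined in the same step), both cyclopropyl ketones attached at once to the purchased six-membered ring, C2 and C8 methyls, both cyclopentenes closed together by reductive carbonyl coupling, ketals removed.
Stereochemistry: the cyclopropane centres come from a ligand-controlled syn-carbomagnesiation; C1, C2, C5 and C6 come from the all-cis dianhydride and the ligand-controlled choice of carbonyl in the double acylation; quaternary C2 keeps its sense because iodomethane enters opposite its three cis neighbours.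

Key step: step 5

Remark: the all-cis dianhydride is taken as purchased (it is sold as a polyimide monomer); otherwise pyromellitic acid is hydrogenated over Rh/C and the all-cis tetraacid dehydrated with Ac2O.
Remark: which hand of the ferrocenyl diphosphine gives the required sense in steps 4 and 5 must be settled by experiment; the ligand named in step 5 stands for the hand that does so there.
Remark: the carbinol centres made in steps 6 and 10 are oxidised back in step 11, so they are carried as epimer mixtures and left open in the SMILES.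

Step 1
Reactants: 1 3-methylbut-2-enal
Product: 2 N'-(3-methylbut-2-en-1-ylidene)-4-methylbenzenesulfonohydrazide (prenal tosylhydrazone)
Conditions: TsNHNH2, MeOH, 0 °C → rt
Reagents that add atoms: 4-methylbenzenesulfonohydrazide, Cc1ccc(cc1)S(=O)(=O)NN
Why: Hydrazone condensation of an aldehyde with a sulfonyl hydrazide is fast at or below room temperature, where the enal hydrazone does not yet cyclise to a pyrazoline.

Step 2
Reactants: 2 prenal tosylhydrazone
Product: 5 3,3-dimethylcyclopropene, via hydrazone sodium salt 3 (not isolated), via 1-diazo-3-methylbut-2-ene 4 (not isolated)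
Conditions: NaOMe, diglyme, rt; then 120–130 °C under N2 sweep, distillate trapped at −78 °C and taken up in cold Et2O
Reagents that add atoms: none
Why: Bamford–Stevens reaction, in which the salt loses sulfinate to the vinyl diazoalkane, N2 is extruded and the alkenylcarbene closes to the cyclopropene, which is swept out of the hot mixture before it can react further.

Step 3
Reactants: 6 2-(2-bromoethyl)-2-methyl-1,3-dioxolane
Product: 7 [2-(2-methyl-1,3-dioxolan-2-yl)ethyl]magnesium bromide (titrated THF solution)
Conditions: Mg turnings, I2 (cat.), THF, 25–30 °C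
Reagents that add atoms: magnesium, [Mg]
Why: Grignard formation by magnesium insertion into a primary C–Br bond, kept at or below 30 °C where this ketal-bearing reagent should be stable.

Step 4
Reactants: 5 3,3-dimethylcyclopropene; 7 ketal Grignard reagent
Product: 9 bromo{(1R,3R)-2,2-dimethyl-3-[2-(2-methyl-1,3-dioxolan-2-yl)ethyl]cyclopropyl}zinc (zinc cis to the chain; used as solution), via cyclopropylmagnesium bromide 8 (not isolated)
Conditions: CuI (5 mol %), 1-[2-(diphenylphosphino)ferrocenyl]ethyldicyclohexylphosphine (Josiphos, 6 mol %; enantiomer chosen for the configuration of 9), Et2O–THF, −40 → 0 °C; then ZnBr2 (1.05 equiv), THF, −20 °C → rt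
Reagents that add atoms: zinc bromide, Br[Zn]Br
Why: Copper-catalysed enantioselective syn-carbomagnesiation of a 3,3-disubstituted cyclopropene, in which the chiral alkylcopper adds across the strained C=C so that chain and metal end up cis and both ring centres are set by the ligand, followed by Mg-to-Zn transmetalation with retention at the configurationally stable cyclopropyl carbon.

Step 5
Reactants: 10 all-cis (meso) cyclohexane-1,2,4,5-tetracarboxylic 1,2:4,5-dianhydride; 9 cyclopropylzinc bromide (2.6 equiv)
Product: 12 (1R,2S,4R,5S)-2,5-bis({(1R,3S)-2,2-dimethyl-3-[2-(2-methyl-1,3-dioxolan-2-yl)ethyl]cyclopropyl}carbonyl)cyclohexane-1,4-dicarboxylic acid (twofold-symmetric all-cis diketo diacid: ketones C3 on C2 and C7 on C6; acids C8 on C1 and C4 on C5), via keto acid anhydride 11 (not isolated)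
Conditions: Pd(OAc)2 (10 mol %), (R)-1-[(Sp)-2-(diphenylphosphino)ferrocenyl]ethyldicyclohexylphosphine (12 mol %), 4-fluorostyrene (0.5 equiv), THF, 0 → 25 °C; aq. citric acid (pH 4)
Reagents that add atoms: none
Why: Zerovalent palladium, formed from Pd(OAc)2 and the organozinc, inserts into one acyl C–O bond of an anhydride ring, the cyclopropyl group passes from zinc to palladium with retention, and reductive elimination releases a cyclopropyl ketone beside a zinc carboxylate; the second ring of 11 reacts the same way. The closest known reaction is the catalytic enantioselective acyl cross-coupling of meso succinic anhydrides with organozinc reagents (a Negishi-type alkylative desymmetrisation). No ring is closed; the two new bonds are C3–cyclopropyl and C7–cyclopropyl. No carbon changes geometry: C1, C2, C5 and C6 are already all cis in meso 10 and take their absolute sense from the chiral diphosphine on palladium, which picks one of the two enantiotopic carbonyls of each ring, while the cyclopropane centres arrive fixed in 9. The step needs the same choice at both rings; the rings are related by the twofold axis, so one catalyst preference serves both, and since 9 is a single enantiomer any wrong choice ends in a separable isomer. A cyclopropyl–palladium species has no easy β-hydride loss, and the cis keto acid should not epimerise under these near-neutral conditions.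

Step 6
Reactants: 12 diketo diacid
Product: 14 lactone keto acid (γ-lactone C7–O–C4(=O) cis-fused at C5–C6; C3 ketone on C2; C8 acid on C1; C7 epimers), via C7-hydroxy keto diacid 13 (not isolated)
Conditions: NaHCO3, NaBH4 (about 0.35 equiv, in portions to about half conversion), EtOH–H2O, 0 °C; then aq. citric acid to pH 4, rt; recovered 12 recycled
Reagents that add atoms: none
Why: Borohydride reduction of a γ-keto carboxylate and lactonisation of the cis γ-hydroxy acid on acidification; the two ketones of 12 are homotopic, so mono-reduction gives a single constitution, and the lactone marks C4 as the future aldehyde carbon while locking C5 and C6 cis.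

Step 7
Reactants: 14 lactone keto acid
Product: 16 C2-methyl lactone keto acid (CH3 on C2 trans to the C1 carboxyl; C3 acyl still cis), via dilithium enolate carboxylate 15 (not isolated)
Conditions: LiN(SiMe3)2 (2.2 equiv), THF, −78 °C; MeI (1.3 equiv), DMPU, −78 → −30 °C; aq. citric acid
Reagents that add atoms: iodomethane, CI
Why: Enolate alkylation of a keto acid dianion, where after the carboxylate the C2–H of the one remaining ketone is the most acidic proton (the cyclopropyl α-H is kinetically inert, the lactone α-H is less acidic), and iodomethane should attack the exocyclic enolate on the face opposite the cis C1 carboxylate and the cis-fused lactone.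

Step 8
Reactants: 16 C2-methyl lactone keto acid
Product: 17 S-ethyl thioester of 16 at C8
Conditions: EtSH, EDC·HCl, DMAP (cat.), CH2Cl2, 0 °C → rt
Reagents that add atoms: ethanethiol, CCS
Why: Steglich-type carbodiimide thioesterification of the carboxylic acid, run cold so that C1 is not epimerised through a ketene.

Step 9
Reactants: 17 thioester
Product: 18 lactone diketone (C8 now a methyl ketone; C3 ketone and lactone unchanged)
Conditions: MeZnI (3 equiv, THF solution), PdCl2(PPh3)2 (10 mol %), toluene–THF, rt
Reagents that add atoms: methylzinc iodide, C[Zn]I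
Why: Fukuyama coupling, in which zerovalent palladium inserts into the thioester C–S bond and methyl is transferred from zinc, a ketone synthesis that leaves the existing ketone, the lactone and the ketals untouched.

Step 10
Reactants: 18 lactone diketone
Product: 19 tetraol (C3–OH; C4H2–OH; C7–OH; C8(H)(CH3)–OH; carbinol epimers)
Conditions: LiAlH4, THF, 0 °C → rt; then H2O, aq. NaOH
Reagents that add atoms: none
Why: Exhaustive hydride reduction opens the lactone to the 1,4-diol and takes both ketones to alcohols, so no carbonyl group has to be told from another.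

Step 11
Reactants: 19 tetraol
Product: 20 tetracarbonyl compound (C3 cyclopropyl ketone on C2; C4 aldehyde on C5; C7 cyclopropyl ketone on C6; C8 methyl ketone on C1; all cis; used at once)
Conditions: (COCl)2, DMSO, CH2Cl2, −78 → −60 °C; iPr2NEt, −78 → −40 °C; pH 7 buffer
Reagents that add atoms: none
Why: Swern oxidation activates all four hydroxyls as alkoxysulfonium ions before base is added, so the 1,4-diol pair cannot pass through a lactol to a lactone, and the hindered amine at low temperature should spare the C5 centre next to the aldehyde.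

Step 12
Reactants: 20 tetracarbonyl compound
Product: 22 bis(ethylene ketal) of the target (syn-tricyclic diene), via C3=C4 ene-dione 21 (not isolated)
Conditions: TiCl3(DME)1.5, zinc–copper couple, DME, reflux; 20 added by syringe pump at high dilution
Reagents that add atoms: none
Why: Twofold intramolecular McMurry coupling, favoured because in either chair of the all-cis ring one 1,3-related carbonyl pair (C3/C4 or C7/C8) is diaxial and set up for five-membered pinacol coupling and deoxygenation on low-valent titanium, the aldehyde pair reacting first and the remaining pair then having only each other (neighbouring carbonyls would give a cyclobutene), with ketals tolerated.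

Step 13
Reactants: 22 bis-ketal
Product: 23 CNP0300925.1
Conditions: PPTS, acetone–H2O (10:1), 45 °C
Reagents that add atoms: water, O
Why: Acid-catalysed ketal hydrolysis under conditions mild enough to leave the vinylcyclopropanes and the strained diene untouched.

Compound list
1 | 3-methylbut-2-enal | CC(C)=CC=O | starting material
2 | N'-(3-methylbut-2-en-1-ylidene)-4-methylbenzenesulfonohydrazide | CC(C)=C/C=N/NS(=O)(=O)c1ccc(C)cc1 | intermediate
3 | sodium salt of 2 (not isolated) | CC(C)=C/C=N/[N-]S(=O)(=O)c1ccc(C)cc1.[Na+] | intermediate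
4 | 1-diazo-3-methylbut-2-ene (not isolated) | CC(C)=CC=[N+]=[N-] | intermediate
5 | 3,3-dimethylcyclopropene | CC1(C)C=C1 | intermediate
6 | 2-(2-bromoethyl)-2-methyl-1,3-dioxolane | CC1(CCBr)OCCO1 | starting material
7 | [2-(2-methyl-1,3-dioxolan-2-yl)ethyl]magnesium bromide | CC1(CC[Mg]Br)OCCO1 | intermediate
8 | {(1R,3R)-2,2-dimethyl-3-[2-(2-methyl-1,3-dioxolan-2-yl)ethyl]cyclopropyl}magnesium bromide (not isolated) | CC1(OCCO1)CC[C@H]1[C@@H]([Mg]Br)C1(C)C | intermediate
9 | bromo{(1R,3R)-2,2-dimethyl-3-[2-(2-methyl-1,3-dioxolan-2-yl)ethyl]cyclopropyl}zinc | CC1(OCCO1)CC[C@H]1[C@@H]([Zn]Br)C1(C)C | intermediate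
10 | all-cis (meso) cyclohexane-1,2,4,5-tetracarboxylic dianhydride | O=C1OC(=O)[C@@H]2C[C@@H]3C(=O)OC(=O)[C@@H]3C[C@H]12 | starting material
11 | mono-acylated keto acid anhydride (C3 ketone on C2, C8 acid on C1, anhydride across C5/C6; not isolated) | CC1(OCCO1)CC[C@H]1[C@@H](C(=O)[C@H]2C[C@H]3C(=O)OC(=O)[C@H]3C[C@H]2C(=O)O)C1(C)C | intermediate
12 | (1R,2S,4R,5S)-2,5-bis({(1R,3S)-2,2-dimethyl-3-[2-(2-methyl-1,3-dioxolan-2-yl)ethyl]cyclopropyl}carbonyl)cyclohexane-1,4-dicarboxylic acid | CC1(OCCO1)CC[C@H]1[C@@H](C(=O)[C@H]2C[C@@H](C(=O)O)[C@H](C[C@H]2C(=O)O)C(=O)[C@@H]3[C@H](CCC4(C)OCCO4)C3(C)C)C1(C)C | intermediate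
13 | C7-hydroxy keto diacid (C7 epimers; not isolated) | CC1(OCCO1)CC[C@H]1[C@@H](C(=O)[C@H]2C[C@@H](C(=O)O)[C@H](C[C@H]2C(=O)O)C(O)[C@@H]3[C@H](CCC4(C)OCCO4)C3(C)C)C1(C)C | intermediate
14 | lactone keto acid (C7–O–C4 γ-lactone, C3 ketone, C8 acid; C7 epimers) | CC1(OCCO1)CC[C@H]1[C@@H](C(=O)[C@H]2C[C@H]3C(=O)OC([C@@H]4[C@H](CCC5(C)OCCO5)C4(C)C)[C@H]3C[C@H]2C(=O)O)C1(C)C | intermediate
15 | dilithium C2 enolate carboxylate of 14 (not isolated) | CC1(OCCO1)CC[C@H]1[C@@H](C([O-])=C2C[C@H]3C(=O)OC([C@@H]4[C@H](CCC5(C)OCCO5)C4(C)C)[C@H]3C[C@H]2C(=O)[O-])C1(C)C.[Li+].[Li+] | intermediate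
16 | C2-methyl lactone keto acid (C7 epimers) | CC1(OCCO1)CC[C@H]1[C@@H](C(=O)[C@@]2(C)C[C@H]3C(=O)OC([C@@H]4[C@H](CCC5(C)OCCO5)C4(C)C)[C@H]3C[C@H]2C(=O)O)C1(C)C | intermediate
17 | C8 S-ethyl thioester of 16 | CC1(OCCO1)CC[C@H]1[C@@H](C(=O)[C@@]2(C)C[C@H]3C(=O)OC([C@@H]4[C@H](CCC5(C)OCCO5)C4(C)C)[C@H]3C[C@H]2C(=O)SCC)C1(C)C | intermediate
18 | lactone diketone (C8 methyl ketone, C3 ketone, lactone; C7 epimers) | CC1(OCCO1)CC[C@H]1[C@@H](C(=O)[C@@]2(C)C[C@H]3C(=O)OC([C@@H]4[C@H](CCC5(C)OCCO5)C4(C)C)[C@H]3C[C@H]2C(C)=O)C1(C)C | intermediate
19 | tetraol (carbinol epimers at C3, C7, C8) | CC1(OCCO1)CC[C@H]1[C@@H](C(O)[C@@]2(C)C[C@@H](CO)[C@H](C[C@H]2C(C)O)C(O)[C@@H]3[C@H](CCC4(C)OCCO4)C3(C)C)C1(C)C | intermediate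
20 | all-cis tetracarbonyl compound (C3 and C7 cyclopropyl ketones, C4 aldehyde, C8 methyl ketone) | CC1(OCCO1)CC[C@H]1[C@@H](C(=O)[C@@]2(C)C[C@@H](C=O)[C@H](C[C@H]2C(C)=O)C(=O)[C@@H]3[C@H](CCC4(C)OCCO4)C3(C)C)C1(C)C | intermediate
21 | C3=C4 ene-dione (first cyclopentene closed; not isolated) | CC1(OCCO1)CC[C@H]1[C@@H](C2=C[C@@H]3C[C@@]2(C)[C@H](C(C)=O)C[C@@H]3C(=O)[C@@H]3[C@H](CCC4(C)OCCO4)C3(C)C)C1(C)C | intermediate
22 | bis(ethylene ketal) of the target | CC1(OCCO1)CC[C@H]1[C@@H](C2=C[C@@H]3C[C@@]2(C)[C@H]2C[C@@H]3C([C@@H]3[C@H](CCC4(C)OCCO4)C3(C)C)=C2C)C1(C)C | intermediate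
23 | CNP0300925.1: (1S,2S,5S,6S)-2,8-dimethyl-syn-tricyclo[4.2.1.1(2,5)]deca-3,7-diene with a (1R,3S)-2,2-dimethyl-3-(3-oxobutyl)cyclopropyl group on C3 and on C7 (cyclopropane locant 1 = carbon bonded to the core) | CC(=O)CC[C@H]1[C@@H](C2=C[C@@H]3C[C@@]2(C)[C@H]2C[C@@H]3C([C@@H]3[C@H](CCC(C)=O)C3(C)C)=C2C)C1(C)C | target

Total step count: 13.
Longest linear sequence: 12 steps (1 → 2 → 5 → 9 → 12 → 14 → 16 → 17 → 18 → 19 → 20 → 22 → 23); step 3 is a one-step branch.

Steps most likely to fail

Step 5. The hindered secondary cyclopropyl group may transfer from zinc so slowly that the acyl–palladium intermediate loses CO or is reduced. A mismatched pairing of ligand and chiral reagent may erode the choice of carbonyl, and the second acylation may stall on the zinc carboxylate of 11. The fallback sets out from 10 and returns at 12; it separates the desymmetrisation from the C–C bond formation. Both anhydride rings of 10 are opened with benzyl alcohol under cinchona alkaloid control (quinidine or quinine as the sense requires, toluene, −55 °C) to the twofold-symmetric bis(benzyl hemiester) F1, with benzyl esters on C1 and C5 and free acids on C2 and C6. The acids are converted (EtSH, EDC·HCl, DMAP) into the bis(S-ethyl thioester) F2. Fukuyama coupling of F2 with 9 (PdCl2(PPh3)2, THF–toluene), which no longer has to be enantioselective, forms the same C3– and C7–cyclopropyl bonds and gives the diketo dibenzyl ester F3. Hydrogenolysis (H2, Pd/C, EtOAc) then gives 12.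

Step 12. The gem-dimethylcyclopropane may open through a cyclopropylcarbinyl ketyl radical, carbonyls may pair across the ring (C3 with C7 or C4 with C8), or intermolecular coupling may take over when the strained second closure is slow. The fallback sets out from 20 and returns at 22; it uses no radicals. Fourfold methylenation of 20 with the Tebbe reagent Cp2Ti(CH2)(Cl)AlMe2 (THF–pyridine, −40 °C → rt; not basic, so C5 is safe) gives the tetraene F4. Twofold ring-closing metathesis (second-generation Hoveyda–Grubbs catalyst, toluene, 80 °C, ethene swept out) then closes C3=C4 and C7=C8 to 22.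

Step 7. The crowded dianion may alkylate so slowly that O-methylation, esterification of the carboxylate or proton exchange with the lactone compete, or iodomethane may enter from the wrong face. The fallback sets out from 12 and returns at 16; it methylates before the symmetry is broken by reduction. 12 is converted (allyl bromide, KHCO3, DMF) into the diallyl ester F5. One equivalent of KN(SiMe3)2 and MeI (THF, −78 °C) gives the mono-C2-methyl diallyl ester F6; the two ketones are homotopic and unchanged F5 is recycled. NaBH4 (MeOH, 0 °C) reduces only the C7 ketone, the one not flanked by the quaternary carbon, and the alkoxide closes onto the neighbouring allyl ester to give the lactone allyl ester F7. Pd(PPh3)4 and morpholine (THF, rt) free the C8 acid, which is 16.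

Further compounds
F1 | step 5 | twofold-symmetric bis(benzyl hemiester) of 10 (benzyl esters on C1 and C5, acids on C2 and C6) | OC(=O)[C@H]1C[C@@H](C(=O)OCc2ccccc2)[C@H](C[C@H]1C(=O)OCc3ccccc3)C(=O)O
F2 | step 5 | bis(S-ethyl thioester) of F1 | CCSC(=O)[C@H]1C[C@@H](C(=O)OCc2ccccc2)[C@H](C[C@H]1C(=O)OCc3ccccc3)C(=O)SCC
F3 | step 5 | dibenzyl ester of 12 | CC1(OCCO1)CC[C@H]1[C@@H](C(=O)[C@H]2C[C@@H](C(=O)OCc3ccccc3)[C@H](C[C@H]2C(=O)OCc4ccccc4)C(=O)[C@@H]3[C@H](CCC4(C)OCCO4)C3(C)C)C1(C)C
F4 | step 12 | tetraene from fourfold methylenation of 20 | CC1(OCCO1)CC[C@H]1[C@@H](C(=C)[C@@]2(C)C[C@@H](C=C)[C@H](C[C@H]2C(C)=C)C(=C)[C@@H]3[C@H](CCC4(C)OCCO4)C3(C)C)C1(C)C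
F5 | step 7 | diallyl ester of 12 | CC1(OCCO1)CC[C@H]1[C@@H](C(=O)[C@H]2C[C@@H](C(=O)OCC=C)[C@H](C[C@H]2C(=O)OCC=C)C(=O)[C@@H]3[C@H](CCC4(C)OCCO4)C3(C)C)C1(C)C
F6 | step 7 | mono-C2-methyl diallyl ester | CC1(OCCO1)CC[C@H]1[C@@H](C(=O)[C@@]2(C)C[C@@H](C(=O)OCC=C)[C@H](C[C@H]2C(=O)OCC=C)C(=O)[C@@H]3[C@H](CCC4(C)OCCO4)C3(C)C)C1(C)C
F7 | step 7 | C2-methyl lactone allyl ester (C7 epimers) | CC1(OCCO1)CC[C@H]1[C@@H](C(=O)[C@@]2(C)C[C@H]3C(=O)OC([C@@H]4[C@H](CCC5(C)OCCO5)C4(C)C)[C@H]3C[C@H]2C(=O)OCC=C)C1(C)C
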